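# Obtusane by decarboxylative radical spirocyclization onto a terminal alkyne: synthesis proposal

Atom numbers used throughout: ring A is C1 (bearing the exocyclic CH2), C2, C3, C4 (CHBr), C5 (CMe2) and spiro C6; ring B is C6, C7, C8, C9 (CMeBr), C10 (CHCl), C11. In this numbering the target is (4R,6S,9S,10S).

## The problem

Obtusane (24) is a spiro[5.5]undecane: ring A carries the exocyclic methylene on C1, a secondary bromide on C4 and the gem-dimethyl carbon C5, and ring B carries a tertiary bromide and a methyl group on C9 next to a secondary chloride on C10. The spiro carbon C6 is quaternary and bonded to the quaternary C5, so the bonds around C5–C6 are the hardest to make and polar bond formation there is slow. Four stereocentres are required: C9 and C10 are adjacent and trans, C4 is separated from them by two quaternary carbons and needs its own source of chirality, and C6 is stereogenic only because ring B is unsymmetrical, so the C9/C10 pair can control it through the chair of ring B. The ring B halogens sit the opposite way round to the product of a bromonium ion opened by chloride (bromine is on the tertiary carbon), so alkene bromochlorination is no source for them, and the C4 bromide is neopentyl, so SN2 at C4 is no source for it. One tertiary and two secondary alkyl halides must be carried: they rule out strong base much above 0 °C, tin and silyl radicals, low-valent metals and ionising acid, and the 1,1-disubstituted alkene moves into the ring under acid. The feature that makes the key step possible is the sp2 carbon C1, which bears the exocyclic CH2 and is bonded to the fully substituted C6: this is the arrangement left when a tertiary C6 radical adds to the inner carbon of a terminal alkyne, and a C6 carboxylic acid is a robust precursor of that radical.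

## Retrosynthesis

**C1–C6 (ring A).** Cutting C1–C6 of 24 and placing a carboxyl group on C6 leads to the alkynyl acid 23. Against a cut at C1–C2 or C6–C11, this one removes the ring and the spiro stereocentre together: in the forward direction C6 is a planar radical, so both C6 epimers of 23 serve and nothing upstream has to control the quaternary centre. The forward step must release the radical without touching three C–halogen bonds, close 6-exo-dig faster than the radical is reduced, and bond on the ring B face anti to C10–Cl.

**Protecting groups.** Acid 23 goes back to its tert-butyl ester 22 and to the C-silyl alkyne 21. The C6 ester lies between two quaternary carbons and cannot be saponified; a tert-butyl ester is cleaved by alkyl–oxygen fission with acid, which is indifferent to that crowding. It must survive enolate, hydride and organolithium steps.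

**C2–C3.** Alkyne 21 is cut between C2 and C3 into the propargyl anion of 19 and the primary triflate 20 of bromohydrin 18. A cut at C3–C4 would place a nucleophile or leaving group on the neopentyl C4. The chosen cut leaves C3 as a CH2OH next to C4, which is the reduction product of a C3 carbonyl. The forward step asks for SN2 at a primary triflate that has a bromide on the next carbon, without elimination.

**C4–Br.** Bromohydrin 18 comes from the α-bromo imide 17, this from the acyl oxazolidinone 15, and this from the acid 13. Bromine is put on C4 as an electrophile through an enolate, the one way to make a neopentyl secondary bromide without substitution at that carbon, and the auxiliary supplies the chirality that C9/C10 cannot relay. This removes one stereocentre and leaves a C3 carboxylic acid.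

**Ring B (C6–C11 and C6–C7).** Acid 13 is cut at both ring bonds of C6 into the glutaric half-ester 10 and the five-carbon dielectrophile 11 (triflate at C11, bromide at C7), made from alcohol 8. In 10 the carboxylate blocks enolization at C4, so base can only form the ester enolate at C6. Forming C5–C6 last would need a tertiary electrophile and was not considered further. The precursors are an achiral C7 diacid derivative and an open-chain fragment with two stereocentres. The forward step asks for two enolate alkylations in the presence of a tertiary bromide, the second at a hindered C–H. Half-ester 10 comes from the anhydride 9 in one step.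

**C9–Br and C10–Cl.** Alcohol 8 goes back through ester 7 and silyl ether 6 to hydroxy ester 4, glycidic ester 3, the (E)-enoate 2 and the alkyne 1. Both carbon–halogen bonds are made by SN2 inversion: bromide opens the epoxide at the tertiary β-carbon, and chloride displaces the α-triflate 5. Two inversions on the epoxide of an E alkene equal an anti addition to the Z alkene, which is the trans arrangement of ring B. A lactone-derived (Z)-alkene would need that anti addition directly with bromide on the tertiary carbon, which halonium chemistry does not deliver. The forward steps ask for an enantioselective epoxidation of an enoate and for substitution at C10 without participation by the neighbouring bromine.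

## Roads not taken

**Alternative 1:** Cut C6–C7 by an Ireland–Claisen ring contraction. The ten-membered allylic lactone A1 (ester oxygen on the C1 CH2, tetrasubstituted C1=C6 alkene in ring A) would be converted to its silyl ketene acetal (TBSOTf, Et3N) and rearrange to the spirocyclic C7 acid A2.
- Merits: the [3,3] shift makes the bond to the crowded C6 without ionic or radical addition, the exocyclic methylene appears by allylic transposition, and the constrained transition state may set C6 more reliably than a radical closure. In this respect it is the stronger road.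
- Weak points: A1 needs a tetrasubstituted ring A alkene and a ten-membered lactonisation carried out with the bromochloride in place. The C7 enolate has the tertiary C9 bromide in the γ position, where three-ring closure and elimination compete. A2 still carries a carboxyl group on C7 that has to be removed by a later radical decarboxylation in the presence of two C–Br bonds.
- Comparison: the chosen plan needs the same kind of decarboxylation but uses it to close the ring, and it does not need stereocontrol at C6 before the key step.

**Alternative 2:** Cut C1–C2 by hydroboration and B-alkyl Suzuki coupling. The vinyl enol triflate A3 would be hydroborated with 9-BBN at the vinyl group and closed onto the C1 enol triflate (PdCl2(dppf), AsPh3, Cs2CO3) to give the silyl ether A4.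
- Merits: this ring closure is far better precedented than the radical step chosen here and gives the methylene without regiochemical doubt.
- Weak points: the quaternary C6 next to C5 must already be in A3 as a single configuration, so the hardest problem is moved upstream without any convergence. The warm basic coupling medium endangers the tertiary bromide. C4 arrives as an oxygen function, so the bromide would have to be made afterwards by SN2 with inversion at a neopentyl ring carbon, where elimination and skeletal shifts are the usual outcome.
- Comparison: the chosen plan sets C4–Br by enolate bromination and lets C6 converge, at the price of a less certain ring closure.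

**Alternative 3:** Cut C6–C11 by spiroalkylation. KOtBu would reversibly enolize the C1 ketone of the iodo ketone A5, and the C6 enolate would displace the primary C11 iodide to give the spiro ketone A6, to be methylenated afterwards.
- Merits: it is short and convergent, and the thermodynamic enolate is the one that can close a six-membered ring.
- Weak points: the alkoxide meets a tertiary bromide, a C4 bromide γ to the C2 enolate (three-ring closure) and an iodide vicinal to the C10 chloride (elimination). The configuration at C6 depends on the face of a ring A enolate whose only bias is the remote C4 bromide. The later methylenation has to succeed at a ketone beside the spiro centre.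
- Comparison: the chosen route also makes a bond to C6 by enolate alkylation next to CMe2 (step 8) and is no better there, but at that stage the configuration of C6 does not matter and neither the C4 bromide nor a ketone is present. Alternative 3 would be shorter if its selectivities held.

Key step: step 15

Remarks on the chemistry:
- C6 is stereogenic in 12 to 23 and is carried as a mixture of epimers, since it becomes planar in step 15; names give only the controlled centres.
- The spatial arrangement at C4 is unchanged from 17 to 24. Its descriptor changes from S (17, 18, 20) to R (21 to 24) only because the priorities of its neighbours change.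

## Route

Step 1
Reactants: 1 tert-butyl(but-3-yn-1-yloxy)dimethylsilane
Product: 2 ethyl (2E)-5-[(tert-butyldimethylsilyl)oxy]-3-methylpent-2-enoate
Conditions: AlMe3 (2 equiv), Cp2ZrCl2 (0.25 equiv), CH2Cl2, 0 °C to rt; then ClCO2Et, 0 °C to rt
Reagents that add atoms: trimethylaluminium, C[Al](C)C; ethyl chloroformate, CCOC(=O)Cl
Why: Zirconium-catalysed carboalumination (Negishi) adds methyl and aluminium syn across the terminal alkyne with aluminium on the terminal carbon, and the alkenylalane is acylated by the chloroformate with retention, so the C8 chain ends trans to the ester (E). This brings in the C9 methyl and C11 and fixes the alkene geometry from which both ring B stereocentres derive.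

Step 2
Reactants: 2 ethyl (2E)-5-[(tert-butyldimethylsilyl)oxy]-3-methylpent-2-enoate
Product: 3 ethyl (2S,3R)-3-{2-[(tert-butyldimethylsilyl)oxy]ethyl}-3-methyloxirane-2-carboxylate
Conditions: Shi diacetate ketone (4,5-di-O-acetyl-1,2-O-isopropylidene-β-D-erythro-2,3-hexodiulo-2,6-pyranose, 0.3 equiv), KHSO5 (as 2KHSO5·KHSO4·K2SO4), NaHCO3, Bu4NHSO4, MeCN/aq. Na2EDTA, 0 °C
Reagents that add atoms: potassium peroxymonosulfate, [K+].[O-]S(=O)(=O)OO
Why: Shi asymmetric epoxidation: the chiral dioxirane formed from the ketone transfers oxygen through a spiro transition state, and the diacetate ketone is the variant suited to trans and trisubstituted enoates. The D-fructose series should give the (2S,3R) epoxide, which fixes the absolute sense of C10 and C9 (both are inverted later).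

Step 3
Reactants: 3 ethyl (2S,3R)-3-{2-[(tert-butyldimethylsilyl)oxy]ethyl}-3-methyloxirane-2-carboxylate
Product: 4 ethyl (2R,3S)-3-bromo-5-[(tert-butyldimethylsilyl)oxy]-2-hydroxy-3-methylpentanoate
Conditions: MgBr2·OEt2, Et2O, −20 to 0 °C
Reagents that add atoms: magnesium bromide diethyl etherate, [Mg+2].[Br-].[Br-].CCOCC
Why: Lewis acid opening of a glycidic ester: magnesium bridges the epoxide and ester oxygens and bromide attacks the tertiary β-carbon C9, which is remote from the deactivating carbonyl, with inversion. This places bromine on the tertiary carbon and leaves C10 as a free α-hydroxyl.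

Step 4
Reactants: 4 ethyl (2R,3S)-3-bromo-5-[(tert-butyldimethylsilyl)oxy]-2-hydroxy-3-methylpentanoate
Product: 6 ethyl (2S,3S)-3-bromo-5-[(tert-butyldimethylsilyl)oxy]-2-chloro-3-methylpentanoate, via α-triflate 5 (not isolated)
Conditions: Tf2O, 2,6-lutidine, CH2Cl2, −78 °C; then Bu4NCl, −78 to 0 °C
Reagents that add atoms: tetrabutylammonium chloride, CCCC[N+](CCCC)(CCCC)CCCC.[Cl-]
Why: The α-hydroxy ester is converted to its triflate and displaced by chloride in an SN2 reaction that the adjacent carbonyl accelerates and that inverts C10. With the inversion at C9 in step 3, Br and Cl end up as a formal anti adduct of the Z alkene, which is the trans pair of ring B.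

Step 5
Reactants: 6 ethyl (2S,3S)-3-bromo-5-[(tert-butyldimethylsilyl)oxy]-2-chloro-3-methylpentanoate
Product: 7 ethyl (2S,3S)-3,5-dibromo-2-chloro-3-methylpentanoate
Conditions: Ph3PBr2, CH2Cl2, 0 °C to rt
Reagents that add atoms: triphenylphosphine dibromide, BrP(Br)(c1ccccc1)(c1ccccc1)c1ccccc1
Why: Triphenylphosphine dibromide converts a primary silyl ether directly into the bromide under neutral conditions (bromide takes silicon, the alkoxyphosphonium ion is displaced by bromide). The C7 bromide is the slower of the two electrophiles needed for ring B.

Step 6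
Reactants: 7 ethyl (2S,3S)-3,5-dibromo-2-chloro-3-methylpentanoate
Product: 8 (2S,3S)-3,5-dibromo-2-chloro-3-methylpentan-1-ol
Conditions: i-Bu2AlH (2.5 equiv), CH2Cl2, −78 to −20 °C; aq. KNaC4H4O6 work-up
Reagents that add atoms: none
Why: Hydride reduction of the ester to the primary alcohol at low temperature leaves the C–Br and C–Cl bonds alone. The neutral work-up avoids epoxide formation from the chlorohydrin.

Step 7
Reactants: 9 3,3-dimethylglutaric anhydride
Product: 10 5-tert-butoxy-3,3-dimethyl-5-oxopentanoic acid
Conditions: t-BuOH, DMAP (cat.), N-hydroxysuccinimide (cat.), Et3N, toluene, 110 °C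
Reagents that add atoms: tert-butanol, CC(C)(C)O
Why: Acyl-transfer-catalysed opening of a symmetrical cyclic anhydride by an alcohol gives the half-ester. The tert-butyl ester will sit on C6 and the free acid on C3.

Step 8
Reactants: 8 (2S,3S)-3,5-dibromo-2-chloro-3-methylpentan-1-ol; 10 5-tert-butoxy-3,3-dimethyl-5-oxopentanoic acid
Product: 13 3-[(3S,4S)-4-bromo-1-(tert-butoxycarbonyl)-3-chloro-4-methylcyclohexyl]-3-methylbutanoic acid (C1 epimers), via pentyl triflate 11 (not isolated), via open-chain bromo acid 12 (not isolated)
Conditions: (a) 8, Tf2O, 2,6-lutidine, CH2Cl2, −78 °C, cold aqueous wash; (b) 10, LiN(i-Pr)2 (2.1 equiv), THF, −78 to 0 °C, then 11, −78 °C; (c) LiN(i-Pr)2 (1.2 equiv), DMPU, −78 to 0 °C; H3O+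
Reagents that add atoms: none
Why: The carboxylate of 10 blocks enolization at C4, so the base forms the ester enolate at C6 only, and this dianion is alkylated by the primary triflate 11, which reacts far faster than the primary bromide. A further equivalent of base re-forms the C6 enolate, which closes ring B by 6-exo-tet displacement of the C7 bromide (enolate spiroannulation with a differentiated 1,5-dielectrophile). C6 becomes quaternary as a mixture of epimers, which is of no consequence.

Step 9
Reactants: 13 3-[(3S,4S)-4-bromo-1-(tert-butoxycarbonyl)-3-chloro-4-methylcyclohexyl]-3-methylbutanoic acid (C1 epimers)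
Product: 15 tert-butyl (3S,4S)-1-{4-[(4S)-4-benzyl-2-oxo-1,3-oxazolidin-3-yl]-2-methyl-4-oxobutan-2-yl}-4-bromo-3-chloro-4-methylcyclohexane-1-carboxylate, via mixed pivalic anhydride 14 (not isolated)
Conditions: t-BuCOCl, Et3N, THF, −20 °C; then LiCl, (S)-4-benzyl-2-oxazolidinone, rt
Reagents that add atoms: (S)-4-benzyl-2-oxazolidinone, O=C1N[C@@H](Cc2ccccc2)CO1
Why: N-Acylation of the Evans auxiliary through the mixed pivalic anhydride under LiCl/amine conditions needs no strong base, so the halides are not at risk. The oxazolidinone attacks the less hindered carbonyl of the anhydride.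

Step 10
Reactants: 15 tert-butyl (3S,4S)-1-{4-[(4S)-4-benzyl-2-oxo-1,3-oxazolidin-3-yl]-2-methyl-4-oxobutan-2-yl}-4-bromo-3-chloro-4-methylcyclohexane-1-carboxylate
Product: 17 tert-butyl (3S,4S)-1-{(3S)-4-[(4S)-4-benzyl-2-oxo-1,3-oxazolidin-3-yl]-3-bromo-2-methyl-4-oxobutan-2-yl}-4-bromo-3-chloro-4-methylcyclohexane-1-carboxylate, via dibutylboron enolate 16 (not isolated)
Conditions: Bu2BOTf, i-Pr2NEt, CH2Cl2, −78 to 0 °C; then NBS, −78 °C
Reagents that add atoms: N-bromosuccinimide, O=C1CCC(=O)N1Br
Why: Evans auxiliary-controlled enolate bromination: the (Z)-boron enolate is brominated on the face away from the benzyl group, as established for acyl groups with a tert-alkyl branch, which sets C4 (S in this compound, the arrangement that is R in 24). The remote ring B centres and the C6 epimers should not interfere.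

Step 11
Reactants: 17 tert-butyl (3S,4S)-1-{(3S)-4-[(4S)-4-benzyl-2-oxo-1,3-oxazolidin-3-yl]-3-bromo-2-methyl-4-oxobutan-2-yl}-4-bromo-3-chloro-4-methylcyclohexane-1-carboxylate
Product: 18 tert-butyl (3S,4S)-4-bromo-1-[(3S)-3-bromo-4-hydroxy-2-methylbutan-2-yl]-3-chloro-4-methylcyclohexane-1-carboxylate
Conditions: LiBH4, H2O (1 equiv), Et2O/THF, 0 °C
Reagents that add atoms: none
Why: Reductive removal of the auxiliary with LiBH4 gives the primary alcohol and returns the oxazolidinone. The doubly neopentyl tert-butyl ester and the alkyl halides are not reduced under these conditions, and the cold, weakly basic medium should keep the bromohydrin from closing to the epoxide.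

Step 12
Reactants: 18 tert-butyl (3S,4S)-4-bromo-1-[(3S)-3-bromo-4-hydroxy-2-methylbutan-2-yl]-3-chloro-4-methylcyclohexane-1-carboxylate; 19 1-(trimethylsilyl)propyne
Product: 21 tert-butyl (3S,4S)-4-bromo-1-[(3R)-3-bromo-2-methyl-7-(trimethylsilyl)hept-6-yn-2-yl]-3-chloro-4-methylcyclohexane-1-carboxylate, via primary triflate 20 (not isolated)
Conditions: (a) 18, Tf2O, 2,6-lutidine, CH2Cl2, −78 °C, cold aqueous wash; (b) 19, n-BuLi, THF, −78 to −20 °C; then 20, −78 °C
Reagents that add atoms: none
Why: Lithiated 1-(trimethylsilyl)propyne alkylates at its propargylic carbon, and a primary triflate is displaced at −78 °C, a temperature at which elimination and attack at the hindered secondary bromide should not compete. This forms C2–C3 and brings in C1 and the future methylene carbon.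

Step 13
Reactants: 21 tert-butyl (3S,4S)-4-bromo-1-[(3R)-3-bromo-2-methyl-7-(trimethylsilyl)hept-6-yn-2-yl]-3-chloro-4-methylcyclohexane-1-carboxylate
Product: 22 tert-butyl (3S,4S)-4-bromo-1-[(3R)-3-bromo-2-methylhept-6-yn-2-yl]-3-chloro-4-methylcyclohexane-1-carboxylate
Conditions: K2CO3 (0.2 equiv), MeOH/THF, 0 °C
Reagents that add atoms: none
Why: Methanolysis of the alkynyl C–Si bond with catalytic carbonate is fast at 0 °C. The tertiary bromide is deactivated toward ionisation by the adjacent chlorine and should survive the short exposure.

Step 14
Reactants: 22 tert-butyl (3S,4S)-4-bromo-1-[(3R)-3-bromo-2-methylhept-6-yn-2-yl]-3-chloro-4-methylcyclohexane-1-carboxylate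
Product: 23 (3S,4S)-4-bromo-1-[(3R)-3-bromo-2-methylhept-6-yn-2-yl]-3-chloro-4-methylcyclohexane-1-carboxylic acid (C1 epimers)
Conditions: CF3CO2H/CH2Cl2 (1:4), 0 °C to rt
Reagents that add atoms: none
Why: Acid cleavage of the tert-butyl ester proceeds by alkyl–oxygen fission and is therefore indifferent to the crowding at the acyl carbon. The terminal alkyne and the halides tolerate brief exposure to trifluoroacetic acid.

Step 15
Reactants: 23 (3S,4S)-4-bromo-1-[(3R)-3-bromo-2-methylhept-6-yn-2-yl]-3-chloro-4-methylcyclohexane-1-carboxylic acid (C1 epimers)
Product: 24 obtusane, (2R,6S,8S,9S)-2,9-dibromo-8-chloro-1,1,9-trimethyl-5-methylidenespiro[5.5]undecane (4R,6S,9S,10S in the working numbering)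
Conditions: Ir[dF(CF3)ppy]2(dtbbpy)PF6 (1 mol%), Cs2CO3 (0.2 equiv), methyl thioglycolate (2 mol%), MeCN/DMF (9:1), 1 mM, degassed, blue LEDs (450 nm), rt
Reagents that add atoms: none
Why: Proposed new method: the photoexcited trivalent iridium complex oxidises the carboxylate of 23, CO2 is lost, and the planar tertiary C6 radical (the same from either C6 epimer) adds to the inner alkyne carbon C1, closing ring A; the exocyclic vinyl radical takes a hydrogen atom from the thiol or from acetonitrile, and divalent iridium reduces the thiyl radical to thiolate, which is reprotonated by 23, so the cycle is redox-neutral and base is needed only in catalytic amount. The closest known reactions are the thiol-cocatalysed photoredox hydrodecarboxylation of tertiary acids and the 6-exo-dig cyclization of alkyl radicals onto terminal alkynes under reductive chain conditions; their combination on an unactivated alkyne has not been shown. Ring A closes in the 6-exo-dig mode, preferred over 7-endo on stereoelectronic grounds and helped by the gem-dimethyl group at C5. The only new stereocentre is C6: in the chair of ring B that keeps the C5 branch and both halogens equatorial, C1 should bond along the axial direction on the face anti to C10–Cl, which gives (6S), whereas the other chair would force the alkyne past an axial chlorine. The step needs ring closure to outrun hydrogen transfer to the C6 radical, which the very low thiol concentration is meant to secure, and it needs the three C–halogen bonds to stay intact, which they should because alkyl radicals abstract bromine from alkyl bromides slowly and no halogen is β to a radical centre on the intended path.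

## Compound list

1 | tert-butyl(but-3-yn-1-yloxy)dimethylsilane | C#CCCO[Si](C)(C)C(C)(C)C | starting material
2 | ethyl (2E)-5-[(tert-butyldimethylsilyl)oxy]-3-methylpent-2-enoate | CCOC(=O)/C=C(\C)CCO[Si](C)(C)C(C)(C)C | intermediate
3 | ethyl (2S,3R)-3-{2-[(tert-butyldimethylsilyl)oxy]ethyl}-3-methyloxirane-2-carboxylate | CCOC(=O)[C@H]1O[C@]1(C)CCO[Si](C)(C)C(C)(C)C | intermediate
4 | ethyl (2R,3S)-3-bromo-5-[(tert-butyldimethylsilyl)oxy]-2-hydroxy-3-methylpentanoate | CCOC(=O)[C@@H](O)[C@@](C)(Br)CCO[Si](C)(C)C(C)(C)C | intermediate
5 | ethyl (2R,3S)-3-bromo-5-[(tert-butyldimethylsilyl)oxy]-3-methyl-2-[(trifluoromethanesulfonyl)oxy]pentanoate | CCOC(=O)[C@@H](OS(=O)(=O)C(F)(F)F)[C@@](C)(Br)CCO[Si](C)(C)C(C)(C)C | intermediate (not isolated)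
6 | ethyl (2S,3S)-3-bromo-5-[(tert-butyldimethylsilyl)oxy]-2-chloro-3-methylpentanoate | CCOC(=O)[C@H](Cl)[C@@](C)(Br)CCO[Si](C)(C)C(C)(C)C | intermediate
7 | ethyl (2S,3S)-3,5-dibromo-2-chloro-3-methylpentanoate | CCOC(=O)[C@H](Cl)[C@@](C)(Br)CCBr | intermediate
8 | (2S,3S)-3,5-dibromo-2-chloro-3-methylpentan-1-ol | OC[C@H](Cl)[C@@](C)(Br)CCBr | intermediate
9 | 3,3-dimethylglutaric anhydride (4,4-dimethyloxane-2,6-dione) | CC1(C)CC(=O)OC(=O)C1 | starting material
10 | 5-tert-butoxy-3,3-dimethyl-5-oxopentanoic acid | CC(C)(C)OC(=O)CC(C)(C)CC(=O)O | intermediate
11 | (2S,3S)-3,5-dibromo-2-chloro-3-methylpentyl trifluoromethanesulfonate | O=S(=O)(OC[C@H](Cl)[C@@](C)(Br)CCBr)C(F)(F)F | intermediate (not isolated)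
12 | (6S,7S)-7,9-dibromo-4-(tert-butoxycarbonyl)-6-chloro-3,3,7-trimethylnonanoic acid (C4 epimers, present as its lithium salt) | CC(C)(C)OC(=O)C(C[C@H](Cl)[C@@](C)(Br)CCBr)C(C)(C)CC(=O)O | intermediate (not isolated)
13 | 3-[(3S,4S)-4-bromo-1-(tert-butoxycarbonyl)-3-chloro-4-methylcyclohexyl]-3-methylbutanoic acid (C1 epimers) | CC(C)(C)OC(=O)C1(C(C)(C)CC(=O)O)CC[C@](C)(Br)[C@@H](Cl)C1 | intermediate
14 | mixed anhydride of 13 with pivalic acid | CC(C)(C)OC(=O)C1(C(C)(C)CC(=O)OC(=O)C(C)(C)C)CC[C@](C)(Br)[C@@H](Cl)C1 | intermediate (not isolated)
15 | tert-butyl (3S,4S)-1-{4-[(4S)-4-benzyl-2-oxo-1,3-oxazolidin-3-yl]-2-methyl-4-oxobutan-2-yl}-4-bromo-3-chloro-4-methylcyclohexane-1-carboxylate | CC(C)(C)OC(=O)C1(C(C)(C)CC(=O)N2[C@@H](Cc3ccccc3)COC2=O)CC[C@](C)(Br)[C@@H](Cl)C1 | intermediate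
16 | dibutylboron (Z)-enolate of 15 | CCCCB(CCCC)O/C(N1[C@@H](Cc2ccccc2)COC1=O)=C\C(C)(C)C3(C(=O)OC(C)(C)C)CC[C@](C)(Br)[C@@H](Cl)C3 | intermediate (not isolated)
17 | tert-butyl (3S,4S)-1-{(3S)-4-[(4S)-4-benzyl-2-oxo-1,3-oxazolidin-3-yl]-3-bromo-2-methyl-4-oxobutan-2-yl}-4-bromo-3-chloro-4-methylcyclohexane-1-carboxylate | CC(C)(C)OC(=O)C1(C(C)(C)[C@H](Br)C(=O)N2[C@@H](Cc3ccccc3)COC2=O)CC[C@](C)(Br)[C@@H](Cl)C1 | intermediate
18 | tert-butyl (3S,4S)-4-bromo-1-[(3S)-3-bromo-4-hydroxy-2-methylbutan-2-yl]-3-chloro-4-methylcyclohexane-1-carboxylate | CC(C)(C)OC(=O)C1(C(C)(C)[C@H](Br)CO)CC[C@](C)(Br)[C@@H](Cl)C1 | intermediate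
19 | 1-(trimethylsilyl)propyne | CC#C[Si](C)(C)C | starting material
20 | tert-butyl (3S,4S)-4-bromo-1-{(3S)-3-bromo-2-methyl-4-[(trifluoromethanesulfonyl)oxy]butan-2-yl}-3-chloro-4-methylcyclohexane-1-carboxylate | CC(C)(C)OC(=O)C1(C(C)(C)[C@H](Br)COS(=O)(=O)C(F)(F)F)CC[C@](C)(Br)[C@@H](Cl)C1 | intermediate (not isolated)
21 | tert-butyl (3S,4S)-4-bromo-1-[(3R)-3-bromo-2-methyl-7-(trimethylsilyl)hept-6-yn-2-yl]-3-chloro-4-methylcyclohexane-1-carboxylate | CC(C)(C)OC(=O)C1(C(C)(C)[C@H](Br)CCC#C[Si](C)(C)C)CC[C@](C)(Br)[C@@H](Cl)C1 | intermediate
22 | tert-butyl (3S,4S)-4-bromo-1-[(3R)-3-bromo-2-methylhept-6-yn-2-yl]-3-chloro-4-methylcyclohexane-1-carboxylate | CC(C)(C)OC(=O)C1(C(C)(C)[C@H](Br)CCC#C)CC[C@](C)(Br)[C@@H](Cl)C1 | intermediate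
23 | (3S,4S)-4-bromo-1-[(3R)-3-bromo-2-methylhept-6-yn-2-yl]-3-chloro-4-methylcyclohexane-1-carboxylic acid (C1 epimers) | C#CCC[C@@H](Br)C(C)(C)C1(C(=O)O)CC[C@](C)(Br)[C@@H](Cl)C1 | intermediate
24 | obtusane, (2R,6S,8S,9S)-2,9-dibromo-8-chloro-1,1,9-trimethyl-5-methylidenespiro[5.5]undecane | C=C1CC[C@@H](Br)C(C)(C)[C@]12CC[C@](C)(Br)[C@@H](Cl)C2 | target

## Step count and least certain steps

Total: 15 steps. Longest linear sequence: 14 steps (1 to 24 through steps 1 to 6 and 8 to 15); step 7 is a one-step side branch.

**Step 15 (key step, proposed new method).**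
- What may go wrong: hydrogen transfer to the C6 radical before ring closure (plain hydrodecarboxylation), because addition to an unactivated alkyne is slow. A 1,5-hydrogen shift from the propargylic C2–H competes through the same chain conformation. After closure, hydrogen transfer within the molecule from C8–H or C10–H to the vinyl radical would be followed by loss of a bromine atom from C9. Facial selectivity at C6 rests on a conformational preference of ring B and may be incomplete. Over long irradiation the carboxylate may lactonise onto C4 or C10.
- Fallback (known chemistry), from 23 back to 24: the acid is converted through its chloride ((COCl)2, cat. DMF; then N-hydroxyphthalimide, Et3N) into the N-acyloxyphthalimide F1. Irradiation of F1 with Ru(bpy)3(PF6)2 and Hantzsch ester in CH2Cl2 releases the same C6 radical by reductive fragmentation, without base or thiol. The dihydropyridine gives hydrogen slowly to alkyl radicals and quickly to vinyl radicals, which is the order this cyclization needs.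

**Step 8.**
- What may go wrong: slow deprotonation of the hindered C6–H after the first alkylation, so that the amide base instead removes HBr from the tertiary or the primary bromide. Also possible are three-ring closure of the enolate onto C10 with loss of chloride, and elimination of triflate in the first alkylation.
- Fallback, from 8 (through triflate 11) back to 13: the C5–C6 bond is made by a sigmatropic shift, not by alkylation of a hindered enolate. The lithium enolate of 3-methylbut-2-en-1-yl acetate is alkylated by 11 to give the open-chain ester F2. A second, unhindered enolization closes ring B to the prenyl cyclohexanecarboxylate F3. LiN(i-Pr)2/Me3SiCl gives the silyl ketene acetal F4, which on warming undergoes Ireland–Claisen rearrangement to the acid F5 bearing the 2-methylbut-3-en-2-yl group on C6. tert-Butyl 2,2,2-trichloroacetimidate gives the ester F6; 9-BBN then NaBO3·4H2O gives the primary alcohol F7; oxidation (TEMPO, PhI(OAc)2, MeCN/H2O) gives 13.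

**Step 4.**
- What may go wrong: participation of the neighbouring bromine in the open chain, where C–Br can lie antiperiplanar to the triflate. This would give retention at C10 or transposition of the halogens. Loss of HBr across C9–C10 is also possible.
- Fallback, from 4 back to 8: the substitution is done in a ring that forbids participation. Aqueous HF in MeCN, then catalytic TsOH, removes the silyl group and closes the hydroxy lactone F8, in which OH and Br are cis and cannot become antiperiplanar. Triflation gives F9, and Bu4NCl displaces it with inversion to the chloro lactone F10 (a pantolactone-type substitution). LiBH4 gives the diol F11, and Appel bromination (CBr4, PPh3, −20 °C) of the less hindered C7 hydroxyl returns to 8.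

**Step 12.**
- What may go wrong: elimination from the β-bromo triflate under the strongly basic propargyl anion (loss of HOTf or HBr), or migration of bromine through a bromonium ion before the nucleophile arrives.
- Fallback, from 20 back to 22 (21 is bypassed): the chain is added with a less basic nucleophile and the alkyne is made last. Allylmagnesium bromide with catalytic CuI couples with 20 to give the terminal alkene F12. Ozonolysis (O3, then PPh3) gives the aldehyde F13. Dimethyl (1-diazo-2-oxopropyl)phosphonate with K2CO3 in MeOH (Ohira–Bestmann homologation) gives 22.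

**Step 11.**
- What may go wrong: hydride attack at the ring carbonyl of the auxiliary, since the acyl group is very hindered, epoxide closure of the bromohydrin alkoxide, or epimerisation at C4 before reduction.
- Fallback, from 13 back to 18 (steps 9 to 11 are bypassed): catalyst control replaces the auxiliary. BH3·SMe2 reduces the free acid of 13 to the alcohol F7 (the compound also met in the fallback for step 8), and Dess–Martin periodinane gives the aldehyde F14. Enamine-catalysed α-bromination follows, using 4,4-dibromo-2,6-di-tert-butylcyclohexa-2,5-dienone and the enantiomer of 2,5-diphenylpyrrolidine that delivers the (S)-bromide. This gives the bromo aldehyde F15, which NaBH4 reduces in the same flask to 18.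

## Further compounds

F1 | step 15 | 1,3-dioxoisoindolin-2-yl (3S,4S)-4-bromo-1-[(3R)-3-bromo-2-methylhept-6-yn-2-yl]-3-chloro-4-methylcyclohexane-1-carboxylate | C#CCC[C@@H](Br)C(C)(C)C1(C(=O)ON2C(=O)c3ccccc3C2=O)CC[C@](C)(Br)[C@@H](Cl)C1
F2 | step 8 | 3-methylbut-2-en-1-yl (4S,5S)-5,7-dibromo-4-chloro-5-methylheptanoate | CC(C)=CCOC(=O)CC[C@H](Cl)[C@@](C)(Br)CCBr
F3 | step 8 | 3-methylbut-2-en-1-yl (3S,4S)-4-bromo-3-chloro-4-methylcyclohexane-1-carboxylate | CC(C)=CCOC(=O)C1CC[C@](C)(Br)[C@@H](Cl)C1
F4 | step 8 | trimethylsilyl ketene acetal of F3 | CC(C)=CCOC(O[Si](C)(C)C)=C1CC[C@](C)(Br)[C@@H](Cl)C1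
F5 | step 8 | (3S,4S)-4-bromo-3-chloro-4-methyl-1-(2-methylbut-3-en-2-yl)cyclohexane-1-carboxylic acid | C=CC(C)(C)C1(C(=O)O)CC[C@](C)(Br)[C@@H](Cl)C1
F6 | step 8 | tert-butyl (3S,4S)-4-bromo-3-chloro-4-methyl-1-(2-methylbut-3-en-2-yl)cyclohexane-1-carboxylate | C=CC(C)(C)C1(C(=O)OC(C)(C)C)CC[C@](C)(Br)[C@@H](Cl)C1
F7 | step 8 | tert-butyl (3S,4S)-4-bromo-3-chloro-1-(4-hydroxy-2-methylbutan-2-yl)-4-methylcyclohexane-1-carboxylate | CC(C)(C)OC(=O)C1(C(C)(C)CCO)CC[C@](C)(Br)[C@@H](Cl)C1
F8 | step 4 | (3R,4S)-4-bromo-3-hydroxy-4-methyloxan-2-one | O=C1OCC[C@](C)(Br)[C@@H]1O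
F9 | step 4 | (3R,4S)-4-bromo-4-methyl-2-oxooxan-3-yl trifluoromethanesulfonate | O=C1OCC[C@](C)(Br)[C@@H]1OS(=O)(=O)C(F)(F)F
F10 | step 4 | (3S,4S)-4-bromo-3-chloro-4-methyloxan-2-one | O=C1OCC[C@](C)(Br)[C@H]1Cl
F11 | step 4 | (2S,3S)-3-bromo-2-chloro-3-methylpentane-1,5-diol | OC[C@H](Cl)[C@@](C)(Br)CCO
F12 | step 12 | tert-butyl (3S,4S)-4-bromo-1-[(3R)-3-bromo-2-methylhept-6-en-2-yl]-3-chloro-4-methylcyclohexane-1-carboxylate | CC(C)(C)OC(=O)C1(C(C)(C)[C@H](Br)CCC=C)CC[C@](C)(Br)[C@@H](Cl)C1
F13 | step 12 | tert-butyl (3S,4S)-4-bromo-1-[(3R)-3-bromo-2-methyl-6-oxohexan-2-yl]-3-chloro-4-methylcyclohexane-1-carboxylate | CC(C)(C)OC(=O)C1(C(C)(C)[C@H](Br)CCC=O)CC[C@](C)(Br)[C@@H](Cl)C1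
F14 | step 11 | tert-butyl (3S,4S)-4-bromo-3-chloro-4-methyl-1-(2-methyl-4-oxobutan-2-yl)cyclohexane-1-carboxylate | CC(C)(C)OC(=O)C1(C(C)(C)CC=O)CC[C@](C)(Br)[C@@H](Cl)C1
F15 | step 11 | tert-butyl (3S,4S)-4-bromo-1-[(3S)-3-bromo-2-methyl-4-oxobutan-2-yl]-3-chloro-4-methylcyclohexane-1-carboxylate | CC(C)(C)OC(=O)C1(C(C)(C)[C@H](Br)C=O)CC[C@](C)(Br)[C@@H](Cl)C1
A1 | alternative 1 | ten-membered allylic lactone (ester oxygen on the C1 CH2, C1=C6 alkene in ring A) | O=C1OCC2=C(C[C@H](Cl)[C@@](C)(Br)CC1)C(C)(C)[C@H](Br)CC2
A2 | alternative 1 | spirocyclic C7 carboxylic acid (C7 epimers) | C=C1CC[C@@H](Br)C(C)(C)[C@]12C(C(=O)O)C[C@](C)(Br)[C@@H](Cl)C2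
A3 | alternative 2 | C1 enol triflate with C4 silyl ether and C3 vinyl group on the ring B quaternary carbon | C=C(OS(=O)(=O)C(F)(F)F)[C@]1(C(C)(C)[C@@H](O[Si](C)(C)C(C)(C)C)C=C)CC[C@](C)(Br)[C@@H](Cl)C1
A4 | alternative 2 | spirocyclic C4 silyl ether with exocyclic methylene | C=C1CC[C@H](O[Si](C)(C)C(C)(C)C)C(C)(C)[C@]12CC[C@](C)(Br)[C@@H](Cl)C2
A5 | alternative 3 | ring A bromo ketone with the bromochloro iodide chain on C6 | O=C1CC[C@@H](Br)C(C)(C)C1CC[C@](C)(Br)[C@@H](Cl)CI
A6 | alternative 3 | spiro bromochloro ketone | O=C1CC[C@@H](Br)C(C)(C)[C@]12CC[C@](C)(Br)[C@@H](Cl)C2
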